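Cuts, in retrosynthetic order: the four O-protecting groups; C8–C1'' (ring A carbanion plus a Z-configured C5 allylic bromide); the C4 oxygen (back to the flavan CH2); C3–C4 of ring C, undone by placing a nitrogen atom between the two carbons; then that N–C4 bond (imine reduction) and O1–C8a (fluoride displacement).
Enabling feature: O1, C2 with its ring B substituent, and C3 form the O–CH(aryl)–CH2 backbone of (R)-norepinephrine. The amine nitrogen hangs on C3 exactly where C4, a benzylic carbon of ring A, must be attached.
Forward order: ring A is attached to the carbinol oxygen (O1–C8a), a seven-membered 1,4-benzoxazepine is closed through nitrogen, and excision of that nitrogen contracts it to the six-membered ring C (C3–C4).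
Then C4 is oxygenated, C8 is metalated between O1 and O7 and joined to the side chain, C4 is returned to the ketone, and one acid step frees all hydroxyl groups.
Stereochemistry: C2 is the chiral-pool carbinol carbon, and none of its bonds to O, H, aryl or CH2 is ever broken (R becomes S only through a priority change). The Z alkene comes from anti-carbomagnesiation of propargyl alcohol and is carried on with retention.

Key step: step 6

Assumption: (R)-norepinephrine is used as the enantiopure free base, and flavonoid numbering (O1, C2 to C4, C4a, C5 to C8, C8a, primed ring B, doubly primed side chain) is applied to all intermediates, C5 and C9 of the benzoxazepines being the future C4 and C8.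

Step 1
Reactants: 1 (R)-norepinephrine
Product: 2 (R)-N-tritylnorepinephrine
Conditions: TrCl (1.05 equiv), Et3N, DMF, 0 °C to rt, under argon
Reagents that add atoms: trityl chloride, ClC(c1ccccc1)(c1ccccc1)c1ccccc1
Why: SN1-type N-tritylation: with a tertiary amine as the only base the phenols stay protonated and the primary amine is the sole good nucleophile for the trityl cation, and the carbonyl-free trityl group is chosen because a carbamate would be attacked by the neighbouring alkoxide of step 4 to give an oxazolidinone.

Step 2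
Reactants: 2 (R)-N-tritylnorepinephrine
Product: 3 (1R)-1-[3,4-bis(methoxymethoxy)phenyl]-2-(tritylamino)ethanol
Conditions: MOMCl (2.3 equiv), K2CO3, acetone, 0 °C to rt, under argon
Reagents that add atoms: chloromethyl methyl ether, COCCl
Why: Williamson-type acetal ether formation: K2CO3 ionises only the two phenols, so the benzylic alcohol needed in step 4 and the very hindered tritylamine remain free and the carbinol centre is not touched.

Step 3
Reactants: 4 2-fluoro-4-hydroxybenzaldehyde
Product: 5 2-fluoro-4-(methoxymethoxy)benzaldehyde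
Conditions: MOMCl (1.2 equiv), K2CO3, acetone, 0 °C to rt
Reagents that add atoms: chloromethyl methyl ether, COCCl
Why: Williamson-type acetal ether formation: masking the phenol keeps a para-phenoxide from switching off the formyl-activated fluoride displacement of step 4 and installs the metalation-directing group needed at O7 in step 13.

Step 4
Reactants: 3 (1R)-1-[3,4-bis(methoxymethoxy)phenyl]-2-(tritylamino)ethanol; 5 2-fluoro-4-(methoxymethoxy)benzaldehyde
Product: 7 2-{(1R)-1-[3,4-bis(methoxymethoxy)phenyl]-2-(tritylamino)ethoxy}-4-(methoxymethoxy)benzaldehyde, via sodium alkoxide 6 (not isolated)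
Conditions: NaH (1.1 equiv), DMF, 0 °C; then 5 (1.2 equiv), 0 °C to rt
Reagents that add atoms: none
Why: Nucleophilic aromatic substitution by addition–elimination: the ortho-formyl group stabilises the Meisenheimer adduct, the 4-alkoxy group is meta to fluorine and does not oppose it, and since only the O–H bond of the carbinol is broken the O1–C8a bond forms with retention at the future C2.

Step 5
Reactants: 7 2-{(1R)-1-[3,4-bis(methoxymethoxy)phenyl]-2-(tritylamino)ethoxy}-4-(methoxymethoxy)benzaldehyde
Product: 10 (2R)-2-[3,4-bis(methoxymethoxy)phenyl]-8-(methoxymethoxy)-2,3,4,5-tetrahydro-1,4-benzoxazepine, via amino aldehyde 8 (not isolated), via cyclic imine 9 (not isolated)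
Conditions: AcOH–H2O (4:1), 35 °C; then 2-picoline–borane, rt
Reagents that add atoms: none
Why: Acid solvolysis of the N-trityl group followed by intramolecular reductive amination: the protonated tritylamine ionises in aqueous acetic acid that leaves aryl MOM ethers alone, the freed amine condenses with the tethered aldehyde to the seven-membered imine as 2-(2-aminoethoxy)benzaldehydes generally do, and the amine–borane reduces the iminium ion without touching C2.

Step 6
Reactants: 10 (2R)-2-[3,4-bis(methoxymethoxy)phenyl]-8-(methoxymethoxy)-2,3,4,5-tetrahydro-1,4-benzoxazepine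
Product: 14 (2S)-7,3',4'-tris(methoxymethoxy)flavan, via N-alkoxy hydrazide 11 (not isolated), via isodiazene 12 (not isolated), via 1,6-diradical 13 (not isolated)
Conditions: N-(benzyloxy)-N-(pivaloyloxy)-4-(trifluoromethyl)benzamide (1.5 equiv), THF, rt to 45 °C
Reagents that add atoms: none
Why: The ring nitrogen of 10 displaces pivalate from the amide nitrogen of the reagent to give hydrazide 11, whose benzyloxy group migrates to the acyl carbon (HERON-type rearrangement) and releases isodiazene 12; loss of N2 then leaves the singlet 1,6-diradical 13, benzylic at C4 and primary at C3, and the two centres couple to the C3–C4 bond. The closest known reaction type is the nitrogen deletion of cyclic secondary benzylic amines with anomeric amides, which for example contracts tetrahydroisoquinolines to indanes. Ring C closes by intramolecular radical–radical recombination, a six-membered closure whose termini are held together by the C2–O1–C8a–C4a tether, so that the seven-membered ring shrinks by one atom. No stereocentre is created: C2 is never a radical site and keeps its four substituents in place, and its descriptor turns from R to S only because C3 drops below the aryl group once nitrogen has gone. The selectivity needed is recombination ahead of β-scission of the C2–O1 bond (which would give an ortho-quinone methide and a styrene that re-add without stereocontrol) and ahead of tautomerisation of 12 to a hydrazone; it is favoured by the short tether, by the singlet state of a pair born from N2 loss, and by the benzylic stabilisation at C4, which lets N2 leave near room temperature. The enantiomeric purity of 14 should be checked by chiral HPLC at this point, since leakage through the fragmentation path would show up there as racemate.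

Step 7
Reactants: 14 (2S)-7,3',4'-tris(methoxymethoxy)flavan
Product: 16 (2S)-7,3',4'-tris(methoxymethoxy)flavanone, via epimeric flavan-4-ol 15 (not isolated)
Conditions: DDQ (2.3 equiv), CH2Cl2–H2O (10:1), 0 °C to rt
Reagents that add atoms: water, O
Why: DDQ benzylic oxidation by hydride abstraction, known for C4 of alkoxy-substituted flavans: the pseudo-axial C4–H bond is aligned with ring A and its cation is stabilised by O1 (ortho) and the 7-alkoxy group (para), water traps it to 15, this carbinol is oxidised faster still, and the electron-poor aryl ketone 16 ends the sequence with C2 unchanged.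

Step 8
Reactants: 16 (2S)-7,3',4'-tris(methoxymethoxy)flavanone
Product: 17 (2S,4S)-7,3',4'-tris(methoxymethoxy)flavan-4-ol (2,4-cis)
Conditions: NaBH4, MeOH–THF, 0 °C
Reagents that add atoms: none
Why: Borohydride 1,2-reduction of a flavanone: with the 2-aryl group equatorial in the half-chair, hydride arrives along the axial trajectory and gives the equatorial 2,4-cis carbinol (4S), a temporary centre that only hides the enolisable, base-sensitive ketone from the organolithium of step 13.

Step 9
Reactants: 18 propargyl alcohol
Product: 20 (Z)-3-iodo-2-methylprop-2-en-1-ol, via oxamagnesacycle 19 (not isolated)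
Conditions: MeMgBr (2.5 equiv), CuI (10 mol%), THF, −10 °C to rt; then I2, THF, 0 °C
Reagents that add atoms: methylmagnesium bromide, C[Mg]Br; iodine, [I][I]
Why: Copper-catalysed anti-carbomagnesiation of a propargylic alkoxide: methyl is delivered to C2 while magnesium ends on C3 inside a five-membered chelate with the alkoxide oxygen, so that iodinolysis with retention puts iodine cis to CH2OH and fixes the Z geometry.

Step 10
Reactants: 20 (Z)-3-iodo-2-methylprop-2-en-1-ol
Product: 21 (Z)-tert-butyl[(3-iodo-2-methylprop-2-en-1-yl)oxy]dimethylsilane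
Conditions: TBSCl, imidazole, CH2Cl2, 0 °C to rt
Reagents that add atoms: tert-butyldimethylsilyl chloride, CC(C)(C)[Si](C)(C)Cl
Why: Imidazole-promoted silylation of a primary alcohol: the TBS ether withstands the organolithium, copper and periodinane chemistry ahead and falls under the same mild acid as the aryl MOM ethers in step 15.

Step 11
Reactants: 21 (Z)-tert-butyl[(3-iodo-2-methylprop-2-en-1-yl)oxy]dimethylsilane
Product: 23 (Z)-4-(tert-butyldimethylsilyloxy)-3-methylbut-2-en-1-ol, via Z-alkenyllithium 22 (not isolated)
Conditions: t-BuLi (2.1 equiv), Et2O, −78 °C; then anhydrous CH2O in THF, −78 °C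
Reagents that add atoms: formaldehyde, C=O
Why: Iodine–lithium exchange and hydroxymethylation: alkenyl iodides exchange with t-BuLi with retention of geometry, and holding the Z-alkenyllithium at −78 °C in ether and quenching it there with monomeric formaldehyde forestalls the 1,4 oxygen-to-carbon silyl shift open to it on warming.

Step 12
Reactants: 23 (Z)-4-(tert-butyldimethylsilyloxy)-3-methylbut-2-en-1-ol
Product: 24 (Z)-[(4-bromo-2-methylbut-2-en-1-yl)oxy](tert-butyl)dimethylsilane
Conditions: CBr4, PPh3, CH2Cl2, 0 °C
Reagents that add atoms: carbon tetrabromide, BrC(Br)(Br)Br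
Why: Appel bromination: the primary allylic alcohol is displaced by bromide through its oxyphosphonium salt under neutral conditions at 0 °C, which avoids allylic transposition, Z to E isomerisation and loss of the silyl ether.

Step 13
Reactants: 17 (2S,4S)-7,3',4'-tris(methoxymethoxy)flavan-4-ol; 24 (Z)-[(4-bromo-2-methylbut-2-en-1-yl)oxy](tert-butyl)dimethylsilane
Product: 27 (2S,4S)-8-[(2Z)-4-(tert-butyldimethylsilyloxy)-3-methylbut-2-en-1-yl]-7,3',4'-tris(methoxymethoxy)flavan-4-ol, via dilithio species 25 (not isolated), via arylcopper 26 (not isolated)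
Conditions: n-BuLi (2.2 equiv), THF, −20 to 0 °C; CuBr·SMe2 (1.1 equiv), −78 °C; then 24, −78 to 0 °C
Reagents that add atoms: none
Why: Directed ortho-metalation followed by copper-mediated allylic substitution: once the C4 hydroxyl is parked as its lithium alkoxide, the second equivalent of n-BuLi removes the C8 proton, the only one flanked by two oxygens (O1 and the chelating 7-OMOM group) and hence kinetically more acidic than the singly activated C6, C2' and C5' positions or the hindered C2 methine, and the derived aryl derivative of monovalent copper displaces the primary bromide of 24 at its unhindered α-carbon with the Z geometry kept.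

Step 14
Reactants: 27 (2S,4S)-8-[(2Z)-4-(tert-butyldimethylsilyloxy)-3-methylbut-2-en-1-yl]-7,3',4'-tris(methoxymethoxy)flavan-4-ol
Product: 28 (2S)-8-[(2Z)-4-(tert-butyldimethylsilyloxy)-3-methylbut-2-en-1-yl]-7,3',4'-tris(methoxymethoxy)flavanone
Conditions: Dess–Martin periodinane, CH2Cl2, 0 °C to rt
Reagents that add atoms: none
Why: Dess–Martin oxidation: the secondary benzylic carbinol is the only free hydroxyl, and the neutral, non-enolising conditions leave the trisubstituted Z alkene, the silyl ether, the acetals and the C2 centre of the new flavanone intact.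

Step 15
Reactants: 28 (2S)-8-[(2Z)-4-(tert-butyldimethylsilyloxy)-3-methylbut-2-en-1-yl]-7,3',4'-tris(methoxymethoxy)flavanone
Product: 29 (2S)-2-(3,4-dihydroxyphenyl)-7-hydroxy-8-[(2Z)-4-hydroxy-3-methylbut-2-en-1-yl]-2,3-dihydro-4H-chromen-4-one (target)
Conditions: HCl (1.25 M in MeOH), 0 °C to rt, gentle warming if needed; work-up kept below pH 7
Reagents that add atoms: none
Why: Acid-catalysed transacetalisation and desilylation in methanol, the usual release of prenylated flavanones from MOM ethers: the medium stays acidic because the ring opening (retro-oxa-Michael) that would racemise C2 is base-promoted, and it stays dilute and near room temperature so that neither alkene protonation with chroman formation nor ionisation of the primary allylic alcohol competes.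

Compound list
1 | (R)-norepinephrine | NC[C@H](O)c1ccc(O)c(O)c1 | starting material
2 | (R)-N-tritylnorepinephrine, 4-[(1R)-1-hydroxy-2-(tritylamino)ethyl]benzene-1,2-diol | C(c1ccccc1)(c1ccccc1)(c1ccccc1)NC[C@H](O)c1ccc(O)c(O)c1 | intermediate
3 | (1R)-1-[3,4-bis(methoxymethoxy)phenyl]-2-(tritylamino)ethanol | C(c1ccccc1)(c1ccccc1)(c1ccccc1)NC[C@H](O)c1ccc(OCOC)c(OCOC)c1 | intermediate
4 | 2-fluoro-4-hydroxybenzaldehyde | O=Cc1ccc(O)cc1F | starting material
5 | 2-fluoro-4-(methoxymethoxy)benzaldehyde | O=Cc1ccc(OCOC)cc1F | intermediate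
6 | sodium alkoxide of 3 | C(c1ccccc1)(c1ccccc1)(c1ccccc1)NC[C@H]([O-])c1ccc(OCOC)c(OCOC)c1.[Na+] | intermediate
7 | 2-{(1R)-1-[3,4-bis(methoxymethoxy)phenyl]-2-(tritylamino)ethoxy}-4-(methoxymethoxy)benzaldehyde | O=Cc1ccc(OCOC)cc1O[C@H](c1ccc(OCOC)c(OCOC)c1)CNC(c1ccccc1)(c1ccccc1)c1ccccc1 | intermediate
8 | 2-{(1R)-2-amino-1-[3,4-bis(methoxymethoxy)phenyl]ethoxy}-4-(methoxymethoxy)benzaldehyde | O=Cc1ccc(OCOC)cc1O[C@H](c1ccc(OCOC)c(OCOC)c1)CN | intermediate
9 | (2R)-2-[3,4-bis(methoxymethoxy)phenyl]-8-(methoxymethoxy)-2,3-dihydro-1,4-benzoxazepine (cyclic imine) | COCOc1ccc2c(c1)O[C@H](c1ccc(OCOC)c(OCOC)c1)CN=C2 | intermediate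
10 | (2R)-2-[3,4-bis(methoxymethoxy)phenyl]-8-(methoxymethoxy)-2,3,4,5-tetrahydro-1,4-benzoxazepine | COCOc1ccc2c(c1)O[C@H](c1ccc(OCOC)c(OCOC)c1)CNC2 | intermediate
11 | N-(benzyloxy)-N-[(2R)-benzoxazepin-4-yl]-4-(trifluoromethyl)benzamide derived from 10 (N-alkoxy hydrazide) | COCOc1ccc2c(c1)O[C@H](c1ccc(OCOC)c(OCOC)c1)CN(C2)N(OCc1ccccc1)C(=O)c1ccc(cc1)C(F)(F)F | intermediate
12 | isodiazene (1,1-diazene) of 10 | COCOc1ccc2c(c1)O[C@H](c1ccc(OCOC)c(OCOC)c1)C[N+](=[N-])C2 | intermediate
13 | 1,6-diradical, primary at C3 and benzylic at C4, C2 arrangement unchanged | COCOc1ccc([CH2])c(c1)O[C@H](c1ccc(OCOC)c(OCOC)c1)[CH2] | intermediate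
14 | (2S)-7,3',4'-tris(methoxymethoxy)flavan | COCOc1ccc2c(c1)O[C@H](c1ccc(OCOC)c(OCOC)c1)CC2 | intermediate
15 | (2S)-7,3',4'-tris(methoxymethoxy)flavan-4-ol, both C4 epimers | COCOc1ccc2c(c1)O[C@H](c1ccc(OCOC)c(OCOC)c1)CC2O | intermediate
16 | (2S)-7,3',4'-tris(methoxymethoxy)flavanone | COCOc1ccc2c(c1)O[C@H](c1ccc(OCOC)c(OCOC)c1)CC2=O | intermediate
17 | (2S,4S)-7,3',4'-tris(methoxymethoxy)flavan-4-ol (2,4-cis) | COCOc1ccc2c(c1)O[C@H](c1ccc(OCOC)c(OCOC)c1)C[C@@H]2O | intermediate
18 | propargyl alcohol | C#CCO | starting material
19 | 4-methyl-2,5-dihydro-1,2-oxamagnesole (cyclic alkenylmagnesium alkoxide) | CC1=C[Mg]OC1 | intermediate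
20 | (Z)-3-iodo-2-methylprop-2-en-1-ol | C/C(=C/I)CO | intermediate
21 | (Z)-tert-butyl[(3-iodo-2-methylprop-2-en-1-yl)oxy]dimethylsilane | C/C(=C/I)CO[Si](C)(C)C(C)(C)C | intermediate
22 | (Z)-3-(tert-butyldimethylsilyloxy)-2-methylprop-1-enyllithium | C/C(=C/[Li])CO[Si](C)(C)C(C)(C)C | intermediate
23 | (Z)-4-(tert-butyldimethylsilyloxy)-3-methylbut-2-en-1-ol | C/C(=C/CO)CO[Si](C)(C)C(C)(C)C | intermediate
24 | (Z)-[(4-bromo-2-methylbut-2-en-1-yl)oxy](tert-butyl)dimethylsilane | C/C(=C/CBr)CO[Si](C)(C)C(C)(C)C | intermediate
25 | C8-lithio lithium C4-alkoxide of 17 | [Li]c1c(OCOC)ccc2c1O[C@H](c1ccc(OCOC)c(OCOC)c1)C[C@@H]2O[Li] | intermediate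
26 | C8-copper lithium C4-alkoxide of 17 | [Cu]c1c(OCOC)ccc2c1O[C@H](c1ccc(OCOC)c(OCOC)c1)C[C@@H]2O[Li] | intermediate
27 | (2S,4S)-8-[(2Z)-4-(tert-butyldimethylsilyloxy)-3-methylbut-2-en-1-yl]-7,3',4'-tris(methoxymethoxy)flavan-4-ol | C/C(=C/Cc1c(OCOC)ccc2c1O[C@H](c1ccc(OCOC)c(OCOC)c1)C[C@@H]2O)CO[Si](C)(C)C(C)(C)C | intermediate
28 | (2S)-8-[(2Z)-4-(tert-butyldimethylsilyloxy)-3-methylbut-2-en-1-yl]-7,3',4'-tris(methoxymethoxy)flavanone | C/C(=C/Cc1c(OCOC)ccc2c1O[C@H](c1ccc(OCOC)c(OCOC)c1)CC2=O)CO[Si](C)(C)C(C)(C)C | intermediate
29 | (2S)-2-(3,4-dihydroxyphenyl)-7-hydroxy-8-[(2Z)-4-hydroxy-3-methylbut-2-en-1-yl]-2,3-dihydro-4H-chromen-4-one | C/C(=C/Cc1c(O)ccc2c1O[C@H](c1ccc(O)c(O)c1)CC2=O)CO | target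

Total step count: 15.
Longest linear sequence: 10 steps from 1 (steps 1, 2, 4, 5, 6, 7, 8, 13, 14, 15).

Steps most likely to fail

Step 6. Cleavage of the C2–O1 bond in the diradical may compete with radical coupling. Material would then drain into an achiral fragment pair that re-adds without stereocontrol, and the enantiomeric purity would erode. Tautomerisation of the isodiazene to a hydrazone would lower the conversion as well.
The fallback sets out from 5 and comes back at 14. It makes C3–C4 by a polar condensation, sets C2 by catalyst control and closes ring C last at O1–C8a. Commercial 3,4-dihydroxyacetophenone is converted with MOMCl and K2CO3 into 3,4-bis(methoxymethoxy)acetophenone F1. Claisen–Schmidt condensation of this ketone with 5 (Ba(OH)2, MeOH, rt) gives the E enone F2, and hydrogenation (H2, Pd/C, EtOAc) gives the saturated ketone F3. Asymmetric transfer hydrogenation with RuCl[(S,S)-TsDPEN](p-cymene) in HCO2H–Et3N sets the S carbinol F4. KOtBu in DMSO with heating then displaces the fluoride intramolecularly, with retention at the carbinol carbon, to give 14.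

Step 7. Hydride abstraction may occur at C2, whose C–H bond is activated by ring B and O1, with ring opening and loss of the stereocentre. Alternatively the C4 cation may lose a C3 proton to give a flav-3-ene that is oxidised on to a flavylium salt.
The fallback sets out from 4 and comes back at 16. It keeps the ring contraction but steers the oxidation through a free ring A phenol instead of through relative cation stability.
- The phenol of 4 is benzylated (BnBr, K2CO3, acetone) to 4-(benzyloxy)-2-fluorobenzaldehyde F5.
- The operations of steps 4, 5 and 6 then lead through the trityl-protected ether aldehyde F6 and the 8-benzyloxy benzoxazepine F7 to the 7-benzyloxy flavan F8.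
- Hydrogenolysis (H2, Pd/C, EtOAc), which spares the C2–O1 bond as it does in benzylated flavan-3-ols, frees only the ring A phenol and gives the 7-hydroxyflavan F9.
- DDQ in aqueous dioxane oxidises this 4-alkylphenol through its para-quinone methide, whose electrophilic terminus is C4, to the 7-hydroxyflavanone F10.
- MOMCl with i-Pr2NEt in CH2Cl2 returns 16.

Step 13. The crowded arylcopper may attack the γ-carbon of the bromide. The alkene may isomerise from Z to E through an allylcopper intermediate. Capture by the trisubstituted bromide may be slow enough for protonation to win, and some metalation of ring B may compete.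
The fallback sets out from 17 and comes back at 27. It builds the alkene by olefination instead of bringing it in by allylic substitution.
- The C8 anion is generated as before and quenched with the small, fast electrophile allyl bromide to give the 8-allyl flavan-4-ol F11.
- Lemieux–Johnson cleavage (OsO4 cat., NaIO4, 2,6-lutidine, dioxane–H2O) gives the arylacetaldehyde F12.
- Still–Gennari olefination with methyl 2-[bis(2,2,2-trifluoroethoxy)phosphoryl]propanoate (KN(SiMe3)2, 18-crown-6, THF, −78 °C) sets the Z enoate F13.
- i-Bu2AlH in CH2Cl2 at −78 °C reduces it to the diol F14.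
- One equivalent of TBSCl with imidazole silylates the primary allylic hydroxyl in preference to the secondary benzylic one and gives 27.

Further compounds
F1 | step 6 | 3,4-bis(methoxymethoxy)acetophenone | CC(=O)c1ccc(OCOC)c(OCOC)c1
F2 | step 6 | (E)-1-[3,4-bis(methoxymethoxy)phenyl]-3-[2-fluoro-4-(methoxymethoxy)phenyl]prop-2-en-1-one | O=C(/C=C/c1ccc(OCOC)cc1F)c1ccc(OCOC)c(OCOC)c1
F3 | step 6 | 1-[3,4-bis(methoxymethoxy)phenyl]-3-[2-fluoro-4-(methoxymethoxy)phenyl]propan-1-one | O=C(CCc1ccc(OCOC)cc1F)c1ccc(OCOC)c(OCOC)c1
F4 | step 6 | (1S)-1-[3,4-bis(methoxymethoxy)phenyl]-3-[2-fluoro-4-(methoxymethoxy)phenyl]propan-1-ol | O[C@H](c1ccc(OCOC)c(OCOC)c1)CCc1ccc(OCOC)cc1F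
F5 | step 7 | 4-(benzyloxy)-2-fluorobenzaldehyde | O=Cc1ccc(OCc2ccccc2)cc1F
F6 | step 7 | 4-(benzyloxy)-2-{(1R)-1-[3,4-bis(methoxymethoxy)phenyl]-2-(tritylamino)ethoxy}benzaldehyde | O=Cc1ccc(OCc2ccccc2)cc1O[C@H](c1ccc(OCOC)c(OCOC)c1)CNC(c1ccccc1)(c1ccccc1)c1ccccc1
F7 | step 7 | (2R)-8-(benzyloxy)-2-[3,4-bis(methoxymethoxy)phenyl]-2,3,4,5-tetrahydro-1,4-benzoxazepine | c1ccccc1COc1ccc2c(c1)O[C@H](c1ccc(OCOC)c(OCOC)c1)CNC2
F8 | step 7 | (2S)-7-(benzyloxy)-3',4'-bis(methoxymethoxy)flavan | c1ccccc1COc1ccc2c(c1)O[C@H](c1ccc(OCOC)c(OCOC)c1)CC2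
F9 | step 7 | (2S)-7-hydroxy-3',4'-bis(methoxymethoxy)flavan | Oc1ccc2c(c1)O[C@H](c1ccc(OCOC)c(OCOC)c1)CC2
F10 | step 7 | (2S)-7-hydroxy-3',4'-bis(methoxymethoxy)flavanone | Oc1ccc2c(c1)O[C@H](c1ccc(OCOC)c(OCOC)c1)CC2=O
F11 | step 13 | (2S,4S)-8-allyl-7,3',4'-tris(methoxymethoxy)flavan-4-ol | C=CCc1c(OCOC)ccc2c1O[C@H](c1ccc(OCOC)c(OCOC)c1)C[C@@H]2O
F12 | step 13 | [(2S,4S)-4-hydroxy-7,3',4'-tris(methoxymethoxy)flavan-8-yl]acetaldehyde | O=CCc1c(OCOC)ccc2c1O[C@H](c1ccc(OCOC)c(OCOC)c1)C[C@@H]2O
F13 | step 13 | methyl (2Z)-4-[(2S,4S)-4-hydroxy-7,3',4'-tris(methoxymethoxy)flavan-8-yl]-2-methylbut-2-enoate | C/C(=C/Cc1c(OCOC)ccc2c1O[C@H](c1ccc(OCOC)c(OCOC)c1)C[C@@H]2O)C(=O)OC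
F14 | step 13 | (2S,4S)-8-[(2Z)-4-hydroxy-3-methylbut-2-en-1-yl]-7,3',4'-tris(methoxymethoxy)flavan-4-ol | C/C(=C/Cc1c(OCOC)ccc2c1O[C@H](c1ccc(OCOC)c(OCOC)c1)C[C@@H]2O)CO
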